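Ring A of the target is unsubstituted at C-2 and C-3, the two methylene carbons that follow the gem-dimethyl carbon C-1, so a C2=C3 alkene is a traceless precursor of that bond. Ring-closing metathesis of an acyclic 1,7-diene, with hydrogenation in the same flask, should therefore deliver (R)-2-hydroxy-2,6,6-trimethylcyclohexanone in one operation. The diene already holds the C-5 carbinol centre, taken from (S)-lactic acid by self-regeneration of the stereocentre, and the C-6 ketone between two quaternary carbons. Alkoxide-directed acetylide addition then sets C-6 (trans-diol). Alkyne reduction, a Horner–Wadsworth–Emmons coupling and saponification complete the all-E polyene acid.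

Key step: step 4

Remark on the chemistry: carotenoid locants are used (ring A: C-1 gem-dimethyl carbon, C-2 to C-4 methylenes, C-5 methyl carbinol, C-6 chain-bearing carbinol; chain C-7 to C-15, then C-15′ down to the carboxyl carbon C-10′). The target is read as the (5R,6R) trans-diol with an all-E heptaene.

Step 1
Reactants: 1 (S)-lactic acid; 2 pivalaldehyde (2,2-dimethylpropanal)
Product: 3 (2S,5S)-2-tert-butyl-5-methyl-1,3-dioxolan-4-one (cis)
Conditions: TsOH·H2O (cat.), H2SO4 (cat.), pentane, reflux with azeotropic removal of water; crystallisation from pentane–Et2O at −78 °C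
Reagents that add atoms: none
Why: Acid-catalysed acetalisation of the α-hydroxy acid under thermodynamic control should favour the isomer with tert-butyl cis to methyl, the lactic acid centre is untouched, and the cis isomer is purified by crystallisation.

Step 2
Reactants: 3; 4 allyl bromide
Product: 5 (2S,5R)-2-tert-butyl-5-methyl-5-(prop-2-en-1-yl)-1,3-dioxolan-4-one (allyl trans to tert-butyl)
Conditions: LiN(iPr)2 (1.1 equiv), THF, −78 °C; then 4, −78 → −30 °C
Reagents that add atoms: none
Why: Enolate alkylation with self-regeneration of the stereocentre: the tert-butyl group on the acetal carbon shields one face of the planar lithium enolate, so the allyl group should enter trans to it and take the place of the former hydrogen (retention, 5R).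

Step 3
Reactants: 5; 6 prenylmagnesium chloride (3-methylbut-2-en-1-ylmagnesium chloride)
Product: 7 (R)-5-hydroxy-3,3,5-trimethylocta-1,7-dien-4-one
Conditions: Me2C=CHCH2MgCl (1.3 equiv), THF, −78 °C; quench at −78 °C with aq NH4Cl, then rt
Reagents that add atoms: none
Why: Grignard acylation with allylic transposition: the allylic Grignard reagent should attack the activated acylal carbonyl through its tertiary γ-terminus in a six-membered cyclic transition state, the adduct collapses on work-up with loss of pivalaldehyde, and the ketone between two fully substituted carbons should resist a second addition, the stereocentre not being involved.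

Step 4
Reactants: 7
Product: 9 (R)-2-hydroxy-2,6,6-trimethylcyclohexan-1-one, via cyclohexenone 8 (not isolated)
Conditions: second-generation Grubbs catalyst (2 mol %), CH2Cl2 (0.02 M), 40 °C; then solvent exchanged for EtOAc, Pd/C (5 %), H2 (1 atm), rt
Reagents that add atoms: none
Why: The ruthenium alkylidene should load on the unhindered allyl terminus (C-3 side), and intramolecular [2+2] cycloaddition with the neopentyl vinyl group on C-1 followed by cycloreversion forms C2=C3 and expels ethene; palladium-catalysed hydrogenation in the same flask then saturates this alkene to the C2–C3 bond of ring A. The closest known reaction type is ring-closing olefin metathesis of 1,7-dienes to cyclohexenes with an allylic quaternary carbon, combined with one-pot alkene hydrogenation. Ring A is closed as a six-membered carbocycle by metathesis of the two terminal vinyl groups with loss of ethene. No new stereocentre is formed, and the C-5 carbinol carbon is fully substituted and the ketone has no α-hydrogen, so nothing can epimerise. The step needs cyclisation to win over intermolecular metathesis, which the six-membered ring size, high dilution and the Thorpe–Ingold effect of the quaternary carbons C-1 and C-5 should secure, and it needs reduction of the disubstituted C=C beside the hindered ketone, which Pd/C under one atmosphere of H2 should provide.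

Step 5
Reactants: 9; 10 (E)-3-methylpent-2-en-4-yn-1-ol
Product: 11 (1S,2R)-1-[(3E)-5-hydroxy-3-methylpent-3-en-1-yn-1-yl]-2,6,6-trimethylcyclohexane-1,2-diol (trans-diol; alkynyl group cis to the C-5 hydroxyl)
Conditions: 10 (3 equiv), n-BuLi (6 equiv), THF, −78 → 0 °C; then 9, −78 °C → rt; then H2O
Reagents that add atoms: none
Why: Chelation-controlled 1,2-addition of a lithium acetylide to a non-enolisable ketone: the lithium alkoxide of the tertiary hydroxyl should chelate the carbonyl oxygen and hold O-5 in the carbonyl plane, the C-5 methyl and one C-1 methyl then lie axial on the same face, and the slim acetylide should enter from the opposite face, trans to the C-5 methyl, so that the new C-6 hydroxyl ends trans to the C-5 hydroxyl.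

Step 6
Reactants: 11
Product: 12 (1R,2R)-1-[(1E,3E)-5-hydroxy-3-methylpenta-1,3-dien-1-yl]-2,6,6-trimethylcyclohexane-1,2-diol
Conditions: NaAlH2(OCH2CH2OMe)2 (5 equiv), THF, 0 °C → rt; then aqueous potassium sodium tartrate
Reagents that add atoms: none
Why: Hydroxyl-directed trans-hydroalumination of the propargylic alcohol (aluminium hydride reduction of a propargylic alcohol to the E-allylic alcohol) should give the 7E alkene after protonolysis and leave the 9E alkene and both carbinol centres untouched.

Step 7
Reactants: 12
Product: 14 diethyl {(2E,4E)-5-[(1R,2R)-1,2-dihydroxy-2,6,6-trimethylcyclohexyl]-3-methylpenta-2,4-dien-1-yl}phosphonate, via allylic bromide 13 (not isolated)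
Conditions: NBS, Me2S, CH2Cl2, −30 → 0 °C; cold aqueous wash, concentration; then P(OEt)3 (neat), 90 °C
Reagents that add atoms: N-bromosuccinimide, O=C1CCC(=O)N1Br (bromine of 13); triethyl phosphite, CCOP(OCC)OCC
Why: Corey–Kim bromination should convert only the primary allylic alcohol (the two tertiary hydroxyls are too hindered) without allylic shift, and the Michaelis–Arbuzov reaction of the allylic bromide then forms the C–P bond under neutral conditions with the diene geometry retained.

Step 8
Reactants: 15 (2E,4E,6E)-2,7-dimethylocta-2,4,6-trienedial; 16 ethyl (triphenylphosphoranylidene)acetate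
Product: 17 ethyl (2E,4E,6E,8E)-4,9-dimethyl-10-oxodeca-2,4,6,8-tetraenoate
Conditions: 15 (2 equiv), slow addition of 16, CH2Cl2, rt
Reagents that add atoms: none
Why: Wittig olefination with a stabilised ylide is E-selective, and the excess of the symmetrical dialdehyde should direct the reaction to mono-olefination.

Step 9
Reactants: 14; 17
Product: 18 ethyl (2E,4E,6E,8E,10E,12E,14E)-15-[(1R,2R)-1,2-dihydroxy-2,6,6-trimethylcyclohexyl]-4,9,13-trimethylpentadeca-2,4,6,8,10,12,14-heptaenoate
Conditions: KN(SiMe3)2 (3.2 equiv), THF, −78 °C; then 17, −78 → 0 °C; then H2O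
Reagents that add atoms: none
Why: Horner–Wadsworth–Emmons olefination: the allylic phosphonate carbanion (two further equivalents of base hold the tertiary hydroxyls as unreactive alkoxides) should add through its α-carbon to the α-methyl enal and eliminate by way of the favoured trans-oxaphosphetane to give the 11E double bond.

Step 10
Reactants: 18
Product: 19 (2E,4E,6E,8E,10E,12E,14E)-15-[(1R,2R)-1,2-dihydroxy-2,6,6-trimethylcyclohexyl]-4,9,13-trimethylpentadeca-2,4,6,8,10,12,14-heptaenoic acid (the target)
Conditions: KOH, EtOH–THF–H2O, rt, argon, dark; then cold dilute HCl to pH 4–5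
Reagents that add atoms: potassium hydroxide, [K+].[OH-]
Why: Saponification of the ethyl ester by acyl substitution should leave the tertiary diol, the stereocentres and the all-E polyene untouched, and mild acidification frees the acid.

Compound list
1 | (S)-lactic acid | C[C@H](O)C(=O)O | starting material
2 | pivalaldehyde (2,2-dimethylpropanal) | CC(C)(C)C=O | starting material
3 | (2S,5S)-2-tert-butyl-5-methyl-1,3-dioxolan-4-one | C[C@@H]1O[C@H](C(C)(C)C)OC1=O | intermediate
4 | allyl bromide (3-bromoprop-1-ene) | C=CCBr | starting material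
5 | (2S,5R)-2-tert-butyl-5-methyl-5-(prop-2-en-1-yl)-1,3-dioxolan-4-one | C[C@]1(CC=C)O[C@H](C(C)(C)C)OC1=O | intermediate
6 | prenylmagnesium chloride | CC(C)=CC[Mg]Cl | starting material
7 | (R)-5-hydroxy-3,3,5-trimethylocta-1,7-dien-4-one | C=CC(C)(C)C(=O)[C@](C)(O)CC=C | intermediate
8 | (R)-6-hydroxy-2,2,6-trimethylcyclohex-3-en-1-one (not isolated) | O=C1C(C)(C)C=CC[C@@]1(C)O | intermediate
9 | (R)-2-hydroxy-2,6,6-trimethylcyclohexan-1-one | O=C1C(C)(C)CCC[C@@]1(C)O | intermediate
10 | (E)-3-methylpent-2-en-4-yn-1-ol | C#C/C(C)=C/CO | starting material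
11 | (1S,2R)-1-[(3E)-5-hydroxy-3-methylpent-3-en-1-yn-1-yl]-2,6,6-trimethylcyclohexane-1,2-diol (descriptor S at the alkynyl carbinol only because alkynyl outranks C(CH3)2; same spatial arrangement as in the target) | OC/C=C(C)/C#C[C@@]1(O)C(C)(C)CCC[C@@]1(C)O | intermediate
12 | (1R,2R)-1-[(1E,3E)-5-hydroxy-3-methylpenta-1,3-dien-1-yl]-2,6,6-trimethylcyclohexane-1,2-diol | OC/C=C(C)/C=C/[C@@]1(O)C(C)(C)CCC[C@@]1(C)O | intermediate
13 | (1R,2R)-1-[(1E,3E)-5-bromo-3-methylpenta-1,3-dien-1-yl]-2,6,6-trimethylcyclohexane-1,2-diol (not isolated) | BrC/C=C(C)/C=C/[C@@]1(O)C(C)(C)CCC[C@@]1(C)O | intermediate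
14 | diethyl {(2E,4E)-5-[(1R,2R)-1,2-dihydroxy-2,6,6-trimethylcyclohexyl]-3-methylpenta-2,4-dien-1-yl}phosphonate | CCOP(=O)(OCC)C/C=C(C)/C=C/[C@@]1(O)C(C)(C)CCC[C@@]1(C)O | intermediate
15 | (2E,4E,6E)-2,7-dimethylocta-2,4,6-trienedial | O=C/C(C)=C/C=C/C=C(C)/C=O | starting material
16 | ethyl (triphenylphosphoranylidene)acetate | CCOC(=O)C=P(c1ccccc1)(c1ccccc1)c1ccccc1 | starting material
17 | ethyl (2E,4E,6E,8E)-4,9-dimethyl-10-oxodeca-2,4,6,8-tetraenoate | CCOC(=O)/C=C/C(C)=C/C=C/C=C(C)/C=O | intermediate
18 | ethyl (2E,4E,6E,8E,10E,12E,14E)-15-[(1R,2R)-1,2-dihydroxy-2,6,6-trimethylcyclohexyl]-4,9,13-trimethylpentadeca-2,4,6,8,10,12,14-heptaenoate | CCOC(=O)/C=C/C(C)=C/C=C/C=C(C)/C=C/C=C(C)/C=C/[C@@]1(O)C(C)(C)CCC[C@@]1(C)O | intermediate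
19 | (2E,4E,6E,8E,10E,12E,14E)-15-[(1R,2R)-1,2-dihydroxy-2,6,6-trimethylcyclohexyl]-4,9,13-trimethylpentadeca-2,4,6,8,10,12,14-heptaenoic acid | CC(/C=C/C=C(C)/C=C/[C@@]1(O)C(C)(C)CCC[C@@]1(C)O)=C\C=C\C=C(C)\C=C\C(=O)O | target

Total step count: 10. Longest linear sequence: 9 steps (steps 1–7, 9 and 10); step 8 prepares the polyene aldehyde in a side branch.

Steps most likely to fail

1. Step 5. The risk is poor facial selectivity: attack on the face syn to the C-5 methyl would give the cis-diol. Addition to the doubly neopentyl ketone may also be slow. The fallback replaces the lithium alkoxide as control element by an external bidentate chelate on a protected ether. It sets out from 9, which is capped (MOMCl, iPr2NEt, NaI, 1,2-dichloroethane, 60 °C) as (R)-2-(methoxymethoxy)-2,6,6-trimethylcyclohexan-1-one F1. The bis(bromomagnesium) derivative of 10 (10 with two equivalents of EtMgBr) is then added in CH2Cl2–Et2O in the presence of MgBr2·OEt2. The five-membered magnesium chelate between the ketone oxygen and the ether oxygen should lock O-5 in the carbonyl plane, and the axial C-5 methyl should send the acetylide to the opposite face, giving (1S,2R)-1-[(3E)-5-hydroxy-3-methylpent-3-en-1-yn-1-yl]-2-(methoxymethoxy)-2,6,6-trimethylcyclohexan-1-ol F2. Cleavage of the acetal with dilute aqueous HCl in THF comes back to the route at 11.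

2. Step 3. The risk is loss of regiocontrol in the Grignard attack: reaction through the primary terminus would give the linear prenyl ketone. Early collapse of the adduct followed by over-addition is the second risk. The fallback builds the same bond at the aldehyde oxidation level, where γ-selective prenylation is routine. It sets out from 5, which is reduced with LiAlH4 (Et2O, 0 °C) to (R)-2-methylpent-4-ene-1,2-diol F3. Selective oxidation of the primary hydroxyl (TEMPO, PhI(OAc)2, CH2Cl2) should give (R)-2-hydroxy-2-methylpent-4-enal F4. Barbier prenylation (prenyl bromide, In powder, THF–H2O) should then give the γ-adduct (5R)-3,3,5-trimethylocta-1,7-diene-4,5-diol F5, whose C-4 configuration is of no consequence. Oxidation of the secondary alcohol with IBX (EtOAc, 80 °C) comes back to the route at 7.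

3. Step 7. The risks are ionisation or allylic transposition of the dienyl bromide next to the tertiary allylic alcohol, and decomposition during the hot Arbuzov step. The fallback reverses the polarity of the coupling, so that the diol fragment is only ever oxidised under neutral conditions. It sets out from 12 and 17 and comes back to the route at 18.
   - Diol fragment: 12 is oxidised (MnO2, CH2Cl2, rt) to (2E,4E)-5-[(1R,2R)-1,2-dihydroxy-2,6,6-trimethylcyclohexyl]-3-methylpenta-2,4-dienal F6.
   - Polyene fragment: 17 is reduced (NaBH4, EtOH, 0 °C) to ethyl (2E,4E,6E,8E)-10-hydroxy-4,9-dimethyldeca-2,4,6,8-tetraenoate F7. Bromination (CBr4, PPh3, CH2Cl2, 0 °C) gives ethyl (2E,4E,6E,8E)-10-bromo-4,9-dimethyldeca-2,4,6,8-tetraenoate F8, and P(OEt)3 (90 °C) converts it to ethyl (2E,4E,6E,8E)-10-(diethoxyphosphoryl)-4,9-dimethyldeca-2,4,6,8-tetraenoate F9.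
   - Coupling: Horner–Wadsworth–Emmons reaction of F9 (NaN(SiMe3)2, THF, −78 → 0 °C) with F6 should give 18.

Further compounds
F1 | step 5 | (R)-2-(methoxymethoxy)-2,6,6-trimethylcyclohexan-1-one | O=C1C(C)(C)CCC[C@@]1(C)OCOC
F2 | step 5 | (1S,2R)-1-[(3E)-5-hydroxy-3-methylpent-3-en-1-yn-1-yl]-2-(methoxymethoxy)-2,6,6-trimethylcyclohexan-1-ol | OC/C=C(C)/C#C[C@@]1(O)C(C)(C)CCC[C@@]1(C)OCOC
F3 | step 3 | (R)-2-methylpent-4-ene-1,2-diol | OC[C@](C)(O)CC=C
F4 | step 3 | (R)-2-hydroxy-2-methylpent-4-enal | O=C[C@](C)(O)CC=C
F5 | step 3 | (5R)-3,3,5-trimethylocta-1,7-diene-4,5-diol | C=CC(C)(C)C(O)[C@](C)(O)CC=C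
F6 | step 7 | (2E,4E)-5-[(1R,2R)-1,2-dihydroxy-2,6,6-trimethylcyclohexyl]-3-methylpenta-2,4-dienal | O=C/C=C(C)/C=C/[C@@]1(O)C(C)(C)CCC[C@@]1(C)O
F7 | step 7 | ethyl (2E,4E,6E,8E)-10-hydroxy-4,9-dimethyldeca-2,4,6,8-tetraenoate | CCOC(=O)/C=C/C(C)=C/C=C/C=C(C)/CO
F8 | step 7 | ethyl (2E,4E,6E,8E)-10-bromo-4,9-dimethyldeca-2,4,6,8-tetraenoate | CCOC(=O)/C=C/C(C)=C/C=C/C=C(C)/CBr
F9 | step 7 | ethyl (2E,4E,6E,8E)-10-(diethoxyphosphoryl)-4,9-dimethyldeca-2,4,6,8-tetraenoate | CCOC(=O)/C=C/C(C)=C/C=C/C=C(C)/CP(=O)(OCC)OCC
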